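A small charge of starting material, 5 mM in the amber run, loses the same share per minute as 10 mM in the violet run: at 10.0 min they hold 24.5 % and 24.8 %.

| flask | starting material | solid partner | remark | time |
|---|---|---|---|---|
| violet | 10 mM | 2 equiv | the very flask that is asked about, followed so far |  |
| amber | 5 mM | 2 equiv | run made earlier |  |
| flask | 10 mM | 2.00 equiv |  | 80 min |

| run | time / min | product / % | starting material / % |
|---|---|---|---|
| violet | 0.833 | 0 | 88.0 |
| violet | 1.33 | 0 | 83.1 |
| violet | 2.00 | 0.3 | 76.1 |
| violet | 2.50 | 0 | 69.2 |
| violet | 4.00 | 0.4 | 58.1 |
| violet | 6.00 | 1.0 | 43.2 |
| violet | 10.0 | 5.3 | 24.8 |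
| amber | 2.50 | 0 | 71.3 |
| amber | 4.00 | 0.6 | 56.7 |
| amber | 6.00 | 1.7 | 43.0 |
| amber | 10.0 | 5.2 | 24.5 |
| amber | 15.0 | 13.4 | 12.2 |
| amber | 20.0 | 24.0 | 5.3 |
| amber | 30.0 | 46.1 | 1.2 |

(each reading ± 0.5 percentage points)

* how much product there is at 80 min, in percent of the starting material charged
* concentration of fresh partner in solution at 80 min, in percent of saturation

- solid partner is a solid; its amount is given per volume of the solution
- at the start none of the solid partner is in solution
- fresh partner is what solid partner becomes in solution

Taken alone, this first-order step has a constant of 0.149 /min read from amber, which leaves <0.001 % of the starting material at 80 min. The question therefore moves to the next step.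

In amber the gap in the balance, an open intermediate, averages 71.8 % from 10.0 min to 20.0 min and 61.7 % from 20.0 min to 30.0 min. Product rate divided by this pool gives an apparent pseudo-first-order constant, 0.0262 /min and then 0.0358 /min.

The reckoning here assumes that a co-reactant comes from dissolved partner at a steady feed, and on that assumption the constant climbs. The last process is that each product spends one co-reactant, so the constant follows feed times time, less product. Dividing the two constants, a ratio of 1.37, removes the unknown second-order constant and leaves a feed of 0.0373 /min of the amber charge, a reading with wide scatter.

The feed number, the partner fed by a given time in equivalents of the starting material charged, is then 1.49 for the asked flask. This is above one, so the reckoning does not expect the feed to cap product. Against 2.00 equiv charged, the reckoning cannot say whether solid remains at 80 min, and saturation stays in doubt.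

The forecast gives 90 % of product and 90 % of saturation: “With 2 equiv, solid probably remains”.

The flask gives 93.8 % and 73.6 %.

    open intermediate + second intermediate → product (k = 12.0 /M/min)
    fresh partner → second intermediate (k = 0.0620 /min)
    starting material → open intermediate (k = 0.140 /min)
    solid partner ⇌ fresh partner, rate k4*(cs4 - [fresh partner]) while solid is left; crystals form when [fresh partner] > cs4 (solubility = 3.40 mM, k = 1.50 /min)
    fresh partner ⇌ dormant form (K = 0.610, k = 0.250 /min)

At 80.0 min the flask holds 0 % of its solid partner, and product plus second intermediate come to 1.58 equivalents against the feed number of 1.49. The neighbouring flask with 40 mM of starting material, same equivalents and time, has a feed number of 0.373, below one. There product reaches 38.3 %, solid partner keeps 73.4 % of its charge, and open intermediate holds 61.7 %.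

The earlier runs and the new flask are simulated from invented constants; the scatter is artificial.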